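**Outline**

- Cuts: in the lactone, the two exocyclic bonds C4–CH2(aryl) and C3–CH2(aryl); in the side chain, the C7–C8 bond of the glycerol unit and the bond between the phenol oxygen and C8.
- Enabling feature: the five-membered lactone carries its two arylmethyl arms on neighbouring ring carbons, C4 (β to the C=O) and C3 (α), trans to each other. The benzylic carbon of the C4 arm is a former aldehyde carbon of the aryl ring that bears the 4-O-linked threo-glycerol ether. A butenolide can therefore take that arm as a dithiane anion at its β-carbon and the other arm as a benzyl bromide at the α-carbon of the enolate so formed.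
- Forward order: vanillin dithiane, aryloxyacetyl imide, syn aldol, diol, 1,3-dioxane acetonide (a temporary ring, like the dithiane). The lactone ring is not made by cyclisation: it comes from furfural as the menthyloxy butenolide, receives both arms in one pot, and is opened and re-closed only when its acetal carbon is reduced to CH2. Acetonide and benzyl ethers are removed last.
- Stereochemistry: C7/C8 (7R,8R, threo) come from (S)-4-benzyloxazolidin-2-one in the boron aldol. C4 and C3 (both R, trans) are relayed from the 5R acetal carbon of the butenolide, which l-menthol fixes by crystallisation and which is erased at the end.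

Key step: step 11

Remark: locants follow lignan usage (lactone C2 = carbonyl, C3, C4, C5 = OCH2; glycerol C7 = ArCH(OH), C8 = CH(OAr), C9 = CH2OH); the SMILES is read as 3R,4R,7R,8R, and "menthyl" always means (1R,2S,5R)-2-isopropyl-5-methylcyclohexyl.

**Route**

Step 1
Reactants: 1 vanillin
Product: 2 2-(4-hydroxy-3-methoxyphenyl)-1,3-dithiane
Conditions: HS(CH2)3SH, BF3·OEt2 (cat.), CH2Cl2, 0 °C → rt
Reagents that add atoms: 1,3-propanedithiol, SCCCS
Why: Lewis-acid-catalysed dithioacetalisation of an aryl aldehyde is reliable beside a free phenol and turns the aldehyde carbon into the masked acyl anion (Corey–Seebach umpolung) that later becomes the benzylic CH2 on C4.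

Step 2
Reactants: 3 (S)-4-benzyloxazolidin-2-one; 4 chloroacetyl chloride
Product: 6 (S)-4-benzyl-3-(chloroacetyl)oxazolidin-2-one, via lithium oxazolidinide 5 (not isolated)
Conditions: n-BuLi, THF, −78 °C; then 4, −78 → 0 °C
Reagents that add atoms: none
Why: N-acylation of a lithiated oxazolidinone: the nitrogen anion attacks the acid chloride carbonyl far faster than the alkyl chloride, so the α-chloro imide should form without displacement at carbon.

Step 3
Reactants: 2 dithianyl phenol; 6 chloroacetyl imide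
Product: 7 (S)-4-benzyl-3-{[4-(1,3-dithian-2-yl)-2-methoxyphenoxy]acetyl}oxazolidin-2-one
Conditions: K2CO3, acetone, 50 °C
Reagents that add atoms: none
Why: Williamson ether synthesis: the phenoxide displaces chloride from the carbonyl-activated α-carbon by SN2, and carbonate in acetone is too weak a base and nucleophile to cleave the imide or touch the dithiane.

Step 4
Reactants: 7 aryloxyacetyl imide; 8 4-(benzyloxy)-3-methoxybenzaldehyde
Product: 10 (S)-4-benzyl-3-{(2S,3R)-3-[4-(benzyloxy)-3-methoxyphenyl]-2-[4-(1,3-dithian-2-yl)-2-methoxyphenoxy]-3-hydroxypropanoyl}oxazolidin-2-one, via dibutylboron Z-enolate 9 (not isolated)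
Conditions: Bu2BOTf, i-Pr2NEt, CH2Cl2, −78 → 0 °C; 8, −78 → 0 °C; pH 7 buffer–MeOH (no H2O2)
Reagents that add atoms: none
Why: Auxiliary-controlled boron glycolate aldol (Evans syn aldol): soft enolisation gives Z-enolate 9, which reacts through a closed chair (Zimmerman–Traxler) transition state on the face away from the benzyl group of the oxazolidinone, setting C8 (2S in the imide) and C7 (3R) together as the syn pair that corresponds to the threo 7R,8R ether, while the peroxide-free work-up spares the dithiane sulfur.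

Step 5
Reactants: 10 syn-aldol imide
Product: 11 (1R,2R)-1-[4-(benzyloxy)-3-methoxyphenyl]-2-[4-(1,3-dithian-2-yl)-2-methoxyphenoxy]propane-1,3-diol
Conditions: LiBH4, THF–MeOH, 0 °C
Reagents that add atoms: none
Why: Reductive cleavage of the N-acyl oxazolidinone with LiBH4: hydride attacks the exocyclic imide carbonyl selectively, the auxiliary is released intact, and the two stereocentres, neither of which is enolised, pass unchanged into the 1,3-diol.

Step 6
Reactants: 11 threo diol
Product: 12 (4R,5R)-4-[4-(benzyloxy)-3-methoxyphenyl]-5-[4-(1,3-dithian-2-yl)-2-methoxyphenoxy]-2,2-dimethyl-1,3-dioxane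
Conditions: Me2C(OMe)2, PPTS (cat.), CH2Cl2, rt
Reagents that add atoms: 2,2-dimethoxypropane, COC(C)(C)OC
Why: Acid-catalysed transketalisation to the isopropylidene acetal of a 1,3-diol closes a six-membered 1,3-dioxane and removes both O–H groups before the organolithium step, and PPTS is too mild to ionise the benzylic C–O bond or open the dithiane.

Step 7
Reactants: 13 furfural
Product: 15 5-hydroxy-2(5H)-furanone (racemic), via furfural endoperoxide 14 (not isolated)
Conditions: O2, hν (visible), rose bengal (cat.), MeOH, rt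
Reagents that add atoms: oxygen, O=O
Why: Dye-sensitised singlet-oxygen [4+2] cycloaddition to the furan gives endoperoxide 14, whose methanolysis expels the formyl carbon as methyl formate and leaves the hydroxybutenolide, a standard photooxygenation of furfural.

Step 8
Reactants: 15 5-hydroxy-2(5H)-furanone; 16 (1R,2S,5R)-menthol
Product: 18 (5R)-5-[(1R,2S,5R)-menthyloxy]-2(5H)-furanone, via 5S acetal epimer 17 (not isolated)
Conditions: CSA (cat.), toluene, reflux (Dean–Stark); crystallisation from petroleum ether, mother liquor re-equilibrated (CSA) and recrystallised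
Reagents that add atoms: none
Why: Acid-catalysed acetalisation of the lactol with l-menthol gives both C5 epimers, which interconvert through the ring oxocarbenium ion, and since the 5R diastereomer is the less soluble one, crystallisation with acid re-equilibration (crystallisation-induced diastereomer transformation) should funnel the material into 18, the acetal centre being set by the menthyl group.

Step 9
Reactants: 8 4-(benzyloxy)-3-methoxybenzaldehyde
Product: 19 [4-(benzyloxy)-3-methoxyphenyl]methanol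
Conditions: NaBH4, MeOH, 0 °C
Reagents that add atoms: none
Why: Borohydride reduction of an aryl aldehyde to the benzylic alcohol is chemoselective and leaves the benzyl ether alone.

Step 10
Reactants: 19 benzylic alcohol
Product: 20 4-(benzyloxy)-3-methoxybenzyl bromide
Conditions: PBr3, Et2O, 0 °C
Reagents that add atoms: phosphorus tribromide, BrP(Br)Br
Why: Bromination of an electron-rich benzylic alcohol with PBr3 proceeds through the phosphite ester and bromide displacement under conditions that do not cleave aryl benzyl or methyl ethers; the bromide is used promptly.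

Step 11
Reactants: 12 acetonide-protected dithiane; 18 (5R)-menthyloxy butenolide; 20 benzylic bromide
Product: 23 (3R,4R,5R)-3-[4-(benzyloxy)-3-methoxybenzyl]-4-[2-(4-{[(4R,5R)-4-[4-(benzyloxy)-3-methoxyphenyl]-2,2-dimethyl-1,3-dioxan-5-yl]oxy}-3-methoxyphenyl)-1,3-dithian-2-yl]-5-[(1R,2S,5R)-menthyloxy]dihydrofuran-2(3H)-one, via lithiated dithiane 21 (not isolated), via lactone lithium enolate 22 (not isolated)
Conditions: n-BuLi (1.0 equiv), THF, −78 → −30 °C; 18, −78 °C; then 20, DMPU, −78 → −20 °C
Reagents that add atoms: none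
Why: n-BuLi removes the only acidic C–H of 12, the dithiane C2–H, and the sulfur-stabilised benzylic anion 21 adds 1,4 to C4 of butenolide 18 on the face opposite the C5 menthyloxy group, giving lithium enolate 22, which is C-alkylated at C3 by bromide 20 on the face opposite the bulky dithianyl group. The closest known reaction type is the tandem conjugate addition–enolate alkylation of lithiated 2-aryl-1,3-dithianes with 5-alkoxy-2(5H)-furanones and benzylic halides; only the dithiane partner, with its protected 8-O-4 ether, is new. No ring is closed: both exocyclic C–C bonds form on the intact five-membered lactone. C4 (R) is controlled by the 5R acetal centre (anti addition) and C3 (R) by the new C4 substituent (anti alkylation), so the trans,trans adduct should hold all four stereocentres of the target plus the sacrificial acetal centre. The step needs 1,4- over 1,2-addition (soft, delocalised dithiane anion at low temperature), two anti facial selections (C5 and then C4 substituents on the flat ring), C- over O-alkylation (reactive benzylic bromide with DMPU) and a single deprotonation site (glycerol unit masked as acetonide and benzyl ether, one equivalent of base, cold).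

Step 12
Reactants: 23 three-component adduct
Product: 24 (3R,4R,5R)-3-[4-(benzyloxy)-3-methoxybenzyl]-4-(4-{[(4R,5R)-4-[4-(benzyloxy)-3-methoxyphenyl]-2,2-dimethyl-1,3-dioxan-5-yl]oxy}-3-methoxybenzyl)-5-[(1R,2S,5R)-menthyloxy]dihydrofuran-2(3H)-one
Conditions: NiCl2·6H2O, NaBH4, MeOH–THF, 0 °C
Reagents that add atoms: none
Why: Reductive desulfurisation of a benzylic dithioacetal with nickel boride formed in situ (the mild counterpart of Raney nickel hydrogenolysis) cleaves both C–S bonds to leave the C4 arm as CH2, should not hydrogenolyse aryl benzyl ethers or the dioxane, touches no C–H at C3, C4 or C5, and any premature borohydride opening of the acyl acetal would only anticipate the next step.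

Step 13
Reactants: 24 desulfurised menthyloxy lactone
Product: 27 (3R,4R)-3-[4-(benzyloxy)-3-methoxybenzyl]-4-(4-{[(4R,5R)-4-[4-(benzyloxy)-3-methoxyphenyl]-2,2-dimethyl-1,3-dioxan-5-yl]oxy}-3-methoxybenzyl)dihydrofuran-2(3H)-one, via formyl carboxylate 25 (not isolated), via hydroxy carboxylate 26 (not isolated)
Conditions: NaBH4, KOH, EtOH–THF–H2O, rt; then 1 M HCl to pH 3, 0 °C → rt
Reagents that add atoms: potassium hydroxide, [K+].[OH-] (its oxygen enters the carboxylate and can remain as the lactone carbonyl oxygen after re-closure)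
Why: Reductive removal of the alkoxy group of a γ-alkoxy butyrolactone: hydroxide opens the acyl acetal to carboxylate 25 with loss of menthol, borohydride present from the start reduces the freed aldehyde to 26 before it can epimerise, and acidification triggers lactonisation of the γ-hydroxy acid (5-exo-trig), so the acetal carbon becomes C5H2 while the thermodynamically preferred trans C3/C4 arrangement is retained.

Step 14
Reactants: 27 protected sesquilignan lactone
Product: 28 (3R,4R)-3-[4-(benzyloxy)-3-methoxybenzyl]-4-(4-{[(1R,2R)-1-[4-(benzyloxy)-3-methoxyphenyl]-1,3-dihydroxypropan-2-yl]oxy}-3-methoxybenzyl)dihydrofuran-2(3H)-one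
Conditions: AcOH–H2O (4:1), 40 °C
Reagents that add atoms: none
Why: Acid-catalysed hydrolysis of the isopropylidene acetal in aqueous acetic acid frees the 7,9-diol; it is done while both phenols are still benzylated, so the benzylic C7 cannot ionise through a quinone methide and the threo configuration should be kept, and the lactone is stable to these conditions.

Step 15
Reactants: 28 dibenzyl ether diol
Product: 29 target, (3R,4R)-3-(4-hydroxy-3-methoxybenzyl)-4-(4-{[(1R,2R)-1,3-dihydroxy-1-(4-hydroxy-3-methoxyphenyl)propan-2-yl]oxy}-3-methoxybenzyl)dihydrofuran-2(3H)-one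
Conditions: H2 (1 atm), Pd/C, EtOAc–EtOH, rt, stopped at full debenzylation
Reagents that add atoms: none
Why: Palladium-catalysed hydrogenolysis cleaves the two aryl benzyl ethers much faster than the secondary benzylic C7–OH or the aryl alkyl ether under neutral conditions at atmospheric pressure, so stopping at full debenzylation should deliver the target with all four stereocentres intact.

**Compound list**

1 | vanillin (4-hydroxy-3-methoxybenzaldehyde) | COc1cc(C=O)ccc1O | starting material
2 | 2-(4-hydroxy-3-methoxyphenyl)-1,3-dithiane | COc1cc(C2SCCCS2)ccc1O | intermediate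
3 | (S)-4-benzyloxazolidin-2-one | O=C1N[C@@H](Cc2ccccc2)CO1 | starting material
4 | chloroacetyl chloride | ClCC(=O)Cl | starting material
5 | N-lithio-(S)-4-benzyloxazolidin-2-one | [Li]N1C(=O)OC[C@@H]1Cc1ccccc1 | intermediate (not isolated)
6 | (S)-4-benzyl-3-(chloroacetyl)oxazolidin-2-one | O=C(CCl)N1C(=O)OC[C@@H]1Cc1ccccc1 | intermediate
7 | (S)-4-benzyl-3-{[4-(1,3-dithian-2-yl)-2-methoxyphenoxy]acetyl}oxazolidin-2-one | COc1cc(C2SCCCS2)ccc1OCC(=O)N1C(=O)OC[C@@H]1Cc1ccccc1 | intermediate
8 | 4-(benzyloxy)-3-methoxybenzaldehyde | COc1cc(C=O)ccc1OCc1ccccc1 | starting material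
9 | dibutylboron Z-enolate of 7 | COc1cc(C2SCCCS2)ccc1O/C=C(\OB(CCCC)CCCC)N1C(=O)OC[C@@H]1Cc1ccccc1 | intermediate (not isolated)
10 | (S)-4-benzyl-3-{(2S,3R)-3-[4-(benzyloxy)-3-methoxyphenyl]-2-[4-(1,3-dithian-2-yl)-2-methoxyphenoxy]-3-hydroxypropanoyl}oxazolidin-2-one | COc1cc(C2SCCCS2)ccc1O[C@H](C(=O)N1C(=O)OC[C@@H]1Cc1ccccc1)[C@H](O)c1ccc(OCc2ccccc2)c(OC)c1 | intermediate
11 | (1R,2R)-1-[4-(benzyloxy)-3-methoxyphenyl]-2-[4-(1,3-dithian-2-yl)-2-methoxyphenoxy]propane-1,3-diol | COc1cc(C2SCCCS2)ccc1O[C@H](CO)[C@H](O)c1ccc(OCc2ccccc2)c(OC)c1 | intermediate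
12 | (4R,5R)-4-[4-(benzyloxy)-3-methoxyphenyl]-5-[4-(1,3-dithian-2-yl)-2-methoxyphenoxy]-2,2-dimethyl-1,3-dioxane | COc1cc(C2SCCCS2)ccc1O[C@@H]1COC(C)(C)O[C@@H]1c1ccc(OCc2ccccc2)c(OC)c1 | intermediate
13 | furfural | O=Cc1ccco1 | starting material
14 | furfural endoperoxide (1-formyl-2,3,7-trioxabicyclo[2.2.1]hept-5-ene) | O=CC12C=CC(OO1)O2 | intermediate (not isolated)
15 | 5-hydroxy-2(5H)-furanone (racemic) | OC1OC(=O)C=C1 | intermediate
16 | (1R,2S,5R)-menthol | CC(C)[C@@H]1CC[C@@H](C)C[C@H]1O | starting material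
17 | (5S)-5-[(1R,2S,5R)-menthyloxy]-2(5H)-furanone | CC(C)[C@@H]1CC[C@@H](C)C[C@H]1O[C@H]1OC(=O)C=C1 | intermediate (not isolated)
18 | (5R)-5-[(1R,2S,5R)-menthyloxy]-2(5H)-furanone | CC(C)[C@@H]1CC[C@@H](C)C[C@H]1O[C@@H]1OC(=O)C=C1 | intermediate
19 | [4-(benzyloxy)-3-methoxyphenyl]methanol | COc1cc(CO)ccc1OCc1ccccc1 | intermediate
20 | 4-(benzyloxy)-3-methoxybenzyl bromide | COc1cc(CBr)ccc1OCc1ccccc1 | intermediate
21 | 2-lithio derivative of 12 (lithium at the dithiane C2) | COc1cc(C2([Li])SCCCS2)ccc1O[C@@H]1COC(C)(C)O[C@@H]1c1ccc(OCc2ccccc2)c(OC)c1 | intermediate (not isolated)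
22 | lithium enolate of the (4R,5R)-4-dithianyl-5-menthyloxy lactone | [Li]OC1=C[C@@H](C2(SCCCS2)c2ccc(O[C@@H]3COC(C)(C)O[C@@H]3c3ccc(OCc4ccccc4)c(OC)c3)c(OC)c2)[C@H](O[C@@H]2C[C@H](C)CC[C@H]2C(C)C)O1 | intermediate (not isolated)
23 | (3R,4R,5R)-3-[4-(benzyloxy)-3-methoxybenzyl]-4-[2-(4-{[(4R,5R)-4-[4-(benzyloxy)-3-methoxyphenyl]-2,2-dimethyl-1,3-dioxan-5-yl]oxy}-3-methoxyphenyl)-1,3-dithian-2-yl]-5-[(1R,2S,5R)-menthyloxy]dihydrofuran-2(3H)-one | COc1cc(C[C@H]2C(=O)O[C@@H](O[C@@H]3C[C@H](C)CC[C@H]3C(C)C)[C@@H]2C3(SCCCS3)c3ccc(O[C@@H]4COC(C)(C)O[C@@H]4c4ccc(OCc5ccccc5)c(OC)c4)c(OC)c3)ccc1OCc1ccccc1 | intermediate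
24 | (3R,4R,5R)-3-[4-(benzyloxy)-3-methoxybenzyl]-4-(4-{[(4R,5R)-4-[4-(benzyloxy)-3-methoxyphenyl]-2,2-dimethyl-1,3-dioxan-5-yl]oxy}-3-methoxybenzyl)-5-[(1R,2S,5R)-menthyloxy]dihydrofuran-2(3H)-one | COc1cc(C[C@H]2C(=O)O[C@@H](O[C@@H]3C[C@H](C)CC[C@H]3C(C)C)[C@@H]2Cc2ccc(O[C@@H]3COC(C)(C)O[C@@H]3c3ccc(OCc4ccccc4)c(OC)c3)c(OC)c2)ccc1OCc1ccccc1 | intermediate
25 | potassium (2R,3R)-2-[4-(benzyloxy)-3-methoxybenzyl]-3-formyl-4-(4-{[(4R,5R)-4-[4-(benzyloxy)-3-methoxyphenyl]-2,2-dimethyl-1,3-dioxan-5-yl]oxy}-3-methoxyphenyl)butanoate | [K+].[O-]C(=O)[C@H](Cc1ccc(OCc2ccccc2)c(OC)c1)[C@H](C=O)Cc1ccc(O[C@@H]2COC(C)(C)O[C@@H]2c2ccc(OCc3ccccc3)c(OC)c2)c(OC)c1 | intermediate (not isolated)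
26 | potassium (2R,3R)-2-[4-(benzyloxy)-3-methoxybenzyl]-3-(hydroxymethyl)-4-(4-{[(4R,5R)-4-[4-(benzyloxy)-3-methoxyphenyl]-2,2-dimethyl-1,3-dioxan-5-yl]oxy}-3-methoxyphenyl)butanoate | [K+].[O-]C(=O)[C@H](Cc1ccc(OCc2ccccc2)c(OC)c1)[C@H](CO)Cc1ccc(O[C@@H]2COC(C)(C)O[C@@H]2c2ccc(OCc3ccccc3)c(OC)c2)c(OC)c1 | intermediate (not isolated)
27 | (3R,4R)-3-[4-(benzyloxy)-3-methoxybenzyl]-4-(4-{[(4R,5R)-4-[4-(benzyloxy)-3-methoxyphenyl]-2,2-dimethyl-1,3-dioxan-5-yl]oxy}-3-methoxybenzyl)dihydrofuran-2(3H)-one | COc1cc(C[C@H]2C(=O)OC[C@@H]2Cc2ccc(O[C@@H]3COC(C)(C)O[C@@H]3c3ccc(OCc4ccccc4)c(OC)c3)c(OC)c2)ccc1OCc1ccccc1 | intermediate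
28 | (3R,4R)-3-[4-(benzyloxy)-3-methoxybenzyl]-4-(4-{[(1R,2R)-1-[4-(benzyloxy)-3-methoxyphenyl]-1,3-dihydroxypropan-2-yl]oxy}-3-methoxybenzyl)dihydrofuran-2(3H)-one | COc1cc(C[C@H]2C(=O)OC[C@@H]2Cc2ccc(O[C@H](CO)[C@H](O)c3ccc(OCc4ccccc4)c(OC)c3)c(OC)c2)ccc1OCc1ccccc1 | intermediate
29 | (3R,4R)-3-(4-hydroxy-3-methoxybenzyl)-4-(4-{[(1R,2R)-1,3-dihydroxy-1-(4-hydroxy-3-methoxyphenyl)propan-2-yl]oxy}-3-methoxybenzyl)dihydrofuran-2(3H)-one | COc1cc(C[C@H]2C(=O)OC[C@@H]2Cc2ccc(O[C@H](CO)[C@H](O)c3ccc(O)c(OC)c3)c(OC)c2)ccc1O | target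

**Step count and risks**

Total step count: 15. Longest linear sequence: 10 steps (steps 1, 3, 4, 5, 6, 11, 12, 13, 14, 15, from vanillin 1 to 29).

The three steps most likely to fail:

1. Step 11 (three-component coupling). What may go wrong: reversal of the conjugate addition on warming, proton transfer to the hindered enolate, or sluggish alkylation next to the fully substituted dithianyl carbon, so that the bromide is not taken up. The fallback sets out from 12 and 18 and returns at 27. Compound 12 is lithiated and added to 18 as before, but the enolate is protonated at −78 °C with AcOH to give the conjugate adduct (4R,5R)-4-(2-aryl-1,3-dithian-2-yl)-5-menthyloxy lactone F1. Nickel boride (NiCl2·6H2O, NaBH4) then removes the sulfur to give the (4R,5R)-4-arylmethyl-5-menthyloxy lactone F2. NaBH4/KOH followed by acid turns the acetal carbon into CH2 with loss of menthol and gives the (R)-4-arylmethyl butyrolactone F3. Deprotonation of F3 with LiHMDS (THF, −78 °C) and alkylation of the now unhindered enolate with 20, trans to the C4 arm as usual for β-substituted butyrolactones, gives 27.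

2. Step 4 (boron aldol on the dithiane-bearing imide). What may go wrong: interference of the dithiane sulfur with boron enolisation, incomplete release of the aldol from boron without peroxide, and erosion of syn selectivity if enolisation is incomplete. The fallback sets out from 6 and 8, uses purchased 4-bromo-2-methoxyphenol in place of 2, and returns at 12; the aldehyde carbon is brought in only after the aldol. The bromophenol is alkylated with 6 (K2CO3, acetone) to give the bromoaryloxyacetyl imide F4. The same Bu2BOTf/i-Pr2NEt aldol with 8, now with the ordinary H2O2/MeOH/buffer work-up, gives the syn-aldol adduct F5. LiBH4 gives the bromoaryl threo diol F6, and Me2C(OMe)2/PPTS gives the bromoaryl acetonide F7. Bromine–lithium exchange (n-BuLi, THF, −78 °C) and formylation with DMF give the aryl aldehyde F8. Neutral thioacetalisation with 1,3-bis(trimethylsilylthio)propane and catalytic ZnI2 (Et2O, 0 °C → rt), which should leave the acetonide and the benzylic ether intact, gives 12.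

3. Step 12 (desulfurisation). What may go wrong: over-reduction on the nickel surface (hydrogenolysis of the aryl benzyl ethers or benzylic C–O bonds), stalling after the first C–S cleavage at the crowded carbon, or borohydride attack on the acyl acetal. The fallback sets out from 23 and returns at 24 without any new compound. Sulfur is removed by a homogeneous tin hydride radical chain (Bu3SnH in excess, AIBN, toluene, 110 °C). This is the known radical desulfurisation of benzylic dithioacetals; it is neutral, uses no metal surface and no hydride nucleophile, and ethers, acetals and the lactone are inert to it.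

**Further compounds**

F1 | step 11 | (4R,5R)-4-[2-(4-{[(4R,5R)-4-[4-(benzyloxy)-3-methoxyphenyl]-2,2-dimethyl-1,3-dioxan-5-yl]oxy}-3-methoxyphenyl)-1,3-dithian-2-yl]-5-[(1R,2S,5R)-menthyloxy]dihydrofuran-2(3H)-one | O=C1C[C@@H](C2(SCCCS2)c2ccc(O[C@@H]3COC(C)(C)O[C@@H]3c3ccc(OCc4ccccc4)c(OC)c3)c(OC)c2)[C@H](O[C@@H]2C[C@H](C)CC[C@H]2C(C)C)O1
F2 | step 11 | (4R,5R)-4-(4-{[(4R,5R)-4-[4-(benzyloxy)-3-methoxyphenyl]-2,2-dimethyl-1,3-dioxan-5-yl]oxy}-3-methoxybenzyl)-5-[(1R,2S,5R)-menthyloxy]dihydrofuran-2(3H)-one | O=C1C[C@@H](Cc2ccc(O[C@@H]3COC(C)(C)O[C@@H]3c3ccc(OCc4ccccc4)c(OC)c3)c(OC)c2)[C@H](O[C@@H]2C[C@H](C)CC[C@H]2C(C)C)O1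
F3 | step 11 | (R)-4-(4-{[(4R,5R)-4-[4-(benzyloxy)-3-methoxyphenyl]-2,2-dimethyl-1,3-dioxan-5-yl]oxy}-3-methoxybenzyl)dihydrofuran-2(3H)-one | O=C1C[C@@H](Cc2ccc(O[C@@H]3COC(C)(C)O[C@@H]3c3ccc(OCc4ccccc4)c(OC)c3)c(OC)c2)CO1
F4 | step 4 | (S)-4-benzyl-3-[(4-bromo-2-methoxyphenoxy)acetyl]oxazolidin-2-one | COc1cc(Br)ccc1OCC(=O)N1C(=O)OC[C@@H]1Cc1ccccc1
F5 | step 4 | (S)-4-benzyl-3-{(2S,3R)-3-[4-(benzyloxy)-3-methoxyphenyl]-2-(4-bromo-2-methoxyphenoxy)-3-hydroxypropanoyl}oxazolidin-2-one | COc1cc(Br)ccc1O[C@H](C(=O)N1C(=O)OC[C@@H]1Cc1ccccc1)[C@H](O)c1ccc(OCc2ccccc2)c(OC)c1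
F6 | step 4 | (1R,2R)-1-[4-(benzyloxy)-3-methoxyphenyl]-2-(4-bromo-2-methoxyphenoxy)propane-1,3-diol | COc1cc(Br)ccc1O[C@H](CO)[C@H](O)c1ccc(OCc2ccccc2)c(OC)c1
F7 | step 4 | (4R,5R)-4-[4-(benzyloxy)-3-methoxyphenyl]-5-(4-bromo-2-methoxyphenoxy)-2,2-dimethyl-1,3-dioxane | COc1cc(Br)ccc1O[C@@H]1COC(C)(C)O[C@@H]1c1ccc(OCc2ccccc2)c(OC)c1
F8 | step 4 | 4-{[(4R,5R)-4-[4-(benzyloxy)-3-methoxyphenyl]-2,2-dimethyl-1,3-dioxan-5-yl]oxy}-3-methoxybenzaldehyde | COc1cc(C=O)ccc1O[C@@H]1COC(C)(C)O[C@@H]1c1ccc(OCc2ccccc2)c(OC)c1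
F0 | step 12 | none | none
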